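**Retrosynthetic overview**
- The C1 carbinol is set last, by chelation-controlled hydride reduction of the (S)-α-aryloxy ketone.
- The C2–O aryl ether bond is made just before that, by a Mitsunobu union (inversion) of 4-allyl-2,6-dimethoxyphenol with (R)-1-(3,4-dimethoxyphenyl)-2-hydroxypropan-1-one, two C11 halves.
- The hydroxy ketone comes from the Grignard reagent of 4-bromoveratrole (from catechol) and the O-TBS Weinreb amide of methyl (R)-lactate.
- The phenol comes from resorcinol: O-methylation, C2 lithiation/borylation/oxidation, O-allylation, para-Claisen rearrangement.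
- No ring is constructed: both benzene rings are bought (resorcinol, catechol) and only their substituents are installed.

Assumption: the SMILES is read as (1R,2S), the erythro isomer (7R,8S in neolignan numbering); MeI, allyl bromide, TBSCl and MeNHOMe·HCl are treated as reagents; step 4 is an isomerisation and sets nothing free.

**Step 1**
Reactants: 1 resorcinol
Product: 2 1,3-dimethoxybenzene
Conditions: MeI (2.5 equiv), K2CO3 (3 equiv), acetone, reflux
Reagents that add atoms: iodomethane, CI
Why: Double Williamson O-methylation of the phenoxides by SN2 on a reactive methyl electrophile, with no stereocentre involved.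

**Step 2**
Reactants: 2 1,3-dimethoxybenzene
Product: 5 2,6-dimethoxyphenol, via 2,6-dimethoxyphenyllithium 3 (not isolated), via dimethyl (2,6-dimethoxyphenyl)boronate 4 (not isolated)
Conditions: n-BuLi, THF, 0 °C to rt; B(OMe)3, −78 °C to rt; AcOH, 30% H2O2, 0 °C to rt
Reagents that add atoms: hydrogen peroxide, OO
Why: Directed ortho-metalation occurs at C2, flanked by both methoxy groups, and borylation followed by boronate oxidation (aryl shift from B to O) delivers the phenol.

**Step 3**
Reactants: 5 2,6-dimethoxyphenol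
Product: 6 2-(allyloxy)-1,3-dimethoxybenzene
Conditions: allyl bromide (1.2 equiv), K2CO3, acetone, reflux
Reagents that add atoms: allyl bromide, C=CCBr
Why: Williamson ether synthesis of the phenoxide with an activated allylic halide.

**Step 4**
Reactants: 6 2-(allyloxy)-1,3-dimethoxybenzene
Product: 9 4-allyl-2,6-dimethoxyphenol, via 6-allyl-2,6-dimethoxycyclohexa-2,4-dienone 7 (not isolated), via 4-allyl-2,6-dimethoxycyclohexa-2,5-dienone 8 (not isolated)
Conditions: N,N-diethylaniline, 200 °C, sealed tube, argon
Reagents that add atoms: none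
Why: para-Claisen rearrangement, in which the ortho-dienone cannot enolise because both ortho positions carry OMe, so it undergoes a Cope shift to the para position and then tautomerises to the phenol.

**Step 5**
Reactants: 10 catechol
Product: 11 1,2-dimethoxybenzene (veratrole)
Conditions: MeI (2.5 equiv), K2CO3 (3 equiv), acetone, reflux, N2
Reagents that add atoms: iodomethane, CI
Why: Double Williamson O-methylation, run under inert gas to avoid catechol oxidation.

**Step 6**
Reactants: 11 1,2-dimethoxybenzene
Product: 12 4-bromo-1,2-dimethoxybenzene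
Conditions: NBS (1.05 equiv), MeCN, 0 °C to rt
Reagents that add atoms: N-bromosuccinimide, O=C1CCC(=O)N1Br
Why: Electrophilic aromatic bromination, which in MeCN goes selectively para to a methoxy group and gives the 4-bromo isomer.

**Step 7**
Reactants: 13 methyl (R)-lactate
Product: 14 methyl (R)-2-[(tert-butyldimethylsilyl)oxy]propanoate
Conditions: TBSCl, imidazole, DMF, 0 °C to rt
Reagents that add atoms: tert-butyldimethylsilyl chloride, CC(C)(C)[Si](C)(C)Cl
Why: Silyl ether protection of the secondary alcohol, leaving the chiral-pool (R) stereocentre untouched.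

**Step 8**
Reactants: 14 methyl (R)-2-[(tert-butyldimethylsilyl)oxy]propanoate
Product: 15 (R)-2-[(tert-butyldimethylsilyl)oxy]-N-methoxy-N-methylpropanamide
Conditions: MeNHOMe·HCl (1.6 equiv), i-PrMgCl (3.2 equiv), THF, −20 to 0 °C
Reagents that add atoms: N,O-dimethylhydroxylamine hydrochloride, CNOC.Cl
Why: Ester aminolysis by the magnesium amide (Weinreb amide formation), which proceeds at low temperature without epimerising the α-silyloxy centre.

**Step 9**
Reactants: 12 4-bromo-1,2-dimethoxybenzene; 15 (R)-2-[(tert-butyldimethylsilyl)oxy]-N-methoxy-N-methylpropanamide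
Product: 17 (R)-2-[(tert-butyldimethylsilyl)oxy]-1-(3,4-dimethoxyphenyl)propan-1-one, via (3,4-dimethoxyphenyl)magnesium bromide 16 (not isolated)
Conditions: Mg, I2 (cat.), THF, reflux; then 15 (0.75 equiv), THF, 0 °C to rt; cold 1 M HCl
Reagents that add atoms: none
Why: Weinreb ketone synthesis, in which the chelated tetrahedral intermediate stops the Grignard addition at the ketone stage and the (R) centre is not deprotonated.

**Step 10**
Reactants: 17 (R)-2-[(tert-butyldimethylsilyl)oxy]-1-(3,4-dimethoxyphenyl)propan-1-one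
Product: 18 (R)-1-(3,4-dimethoxyphenyl)-2-hydroxypropan-1-one
Conditions: 48% aq. HF, MeCN, 0 °C to rt
Reagents that add atoms: none
Why: Acidic fluoride desilylation under non-enolising conditions, so the base-sensitive α-hydroxy ketone keeps its (R) configuration.

**Step 11**
Reactants: 9 4-allyl-2,6-dimethoxyphenol; 18 (R)-1-(3,4-dimethoxyphenyl)-2-hydroxypropan-1-one
Product: 19 (S)-2-(4-allyl-2,6-dimethoxyphenoxy)-1-(3,4-dimethoxyphenyl)propan-1-one
Conditions: PPh3 (1.5 equiv), DIAD (1.5 equiv), THF, 0 °C to rt
Reagents that add atoms: none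
Why: Mitsunobu etherification, in which the phenoxide (pKa about 10) displaces the carbonyl-activated alkoxyphosphonium by SN2, inverting C2 from (R) to (S) under essentially neutral conditions.

**Step 12**
Reactants: 19 (S)-2-(4-allyl-2,6-dimethoxyphenoxy)-1-(3,4-dimethoxyphenyl)propan-1-one
Product: 20 (1R,2S)-2-(4-allyl-2,6-dimethoxyphenoxy)-1-(3,4-dimethoxyphenyl)propan-1-ol
Conditions: Zn(BH4)2 (about 0.15 M in Et2O, 1.0 equiv), Et2O, −20 °C; aq. NH4Cl
Reagents that add atoms: none
Why: Cram-chelate controlled reduction, where zinc bridges the carbonyl and aryloxy oxygens and hydride attacks from the face of the C2 hydrogen, giving the erythro (anti) alcohol with new C1 = (R); the cold, stoichiometric reagent should leave the allyl group alone.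

**Compound list**
1 | resorcinol | Oc1cccc(O)c1 | starting material
2 | 1,3-dimethoxybenzene | COc1cccc(OC)c1 | intermediate
3 | 2,6-dimethoxyphenyllithium | [Li]c1c(OC)cccc1OC | intermediate (not isolated)
4 | dimethyl (2,6-dimethoxyphenyl)boronate | COB(OC)c1c(OC)cccc1OC | intermediate (not isolated)
5 | 2,6-dimethoxyphenol | COc1cccc(OC)c1O | intermediate
6 | 2-(allyloxy)-1,3-dimethoxybenzene | C=CCOc1c(OC)cccc1OC | intermediate
7 | 6-allyl-2,6-dimethoxycyclohexa-2,4-dien-1-one | C=CCC1(OC)C=CC=C(OC)C1=O | intermediate (not isolated)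
8 | 4-allyl-2,6-dimethoxycyclohexa-2,5-dien-1-one | C=CCC1C=C(OC)C(=O)C(OC)=C1 | intermediate (not isolated)
9 | 4-allyl-2,6-dimethoxyphenol | C=CCc1cc(OC)c(O)c(OC)c1 | intermediate
10 | catechol | Oc1ccccc1O | starting material
11 | 1,2-dimethoxybenzene (veratrole) | COc1ccccc1OC | intermediate
12 | 4-bromo-1,2-dimethoxybenzene | COc1ccc(Br)cc1OC | intermediate
13 | methyl (R)-lactate | C[C@@H](O)C(=O)OC | starting material
14 | methyl (R)-2-[(tert-butyldimethylsilyl)oxy]propanoate | C[C@@H](O[Si](C)(C)C(C)(C)C)C(=O)OC | intermediate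
15 | (R)-2-[(tert-butyldimethylsilyl)oxy]-N-methoxy-N-methylpropanamide | C[C@@H](O[Si](C)(C)C(C)(C)C)C(=O)N(C)OC | intermediate
16 | (3,4-dimethoxyphenyl)magnesium bromide | COc1ccc([Mg]Br)cc1OC | intermediate (not isolated)
17 | (R)-2-[(tert-butyldimethylsilyl)oxy]-1-(3,4-dimethoxyphenyl)propan-1-one | C[C@@H](O[Si](C)(C)C(C)(C)C)C(=O)c1ccc(OC)c(OC)c1 | intermediate
18 | (R)-1-(3,4-dimethoxyphenyl)-2-hydroxypropan-1-one | C[C@@H](O)C(=O)c1ccc(OC)c(OC)c1 | intermediate
19 | (S)-2-(4-allyl-2,6-dimethoxyphenoxy)-1-(3,4-dimethoxyphenyl)propan-1-one | C=CCc1cc(OC)c(O[C@@H](C)C(=O)c2ccc(OC)c(OC)c2)c(OC)c1 | intermediate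
20 | (1R,2S)-2-(4-allyl-2,6-dimethoxyphenoxy)-1-(3,4-dimethoxyphenyl)propan-1-ol | C=CCc1cc(OC)c(O[C@@H](C)[C@H](O)c2ccc(OC)c(OC)c2)c(OC)c1 | target

**Step count**
Total: 12 steps (phenol branch 4, aryl branch 2, lactate branch 2, then 4 steps from the first union).
Longest linear sequence: 6 steps (for example steps 1, 2, 3, 4, 11, 12; the other two branches are equally long).

**Three steps most likely to fail**

Step 11 (Mitsunobu union). The phenol is flanked by two methoxy groups, and the enolisable α-hydroxy ketone may partly racemise or eliminate. The fallback moves the Mitsunobu onto the lactate ester and makes the late union a C–C bond instead. It sets out from 9, which is coupled with 13 (PPh3, DIAD, THF, 0 °C to rt, inversion) to give methyl (S)-2-(4-allyl-2,6-dimethoxyphenoxy)propanoate F1. Treatment with MeNHOMe·HCl and i-PrMgCl in THF at −20 °C converts this into (S)-2-(4-allyl-2,6-dimethoxyphenoxy)-N-methoxy-N-methylpropanamide F2. Addition of the Grignard reagent 16 (made from 12 as in step 9) at 0 °C then gives the ketone, and the fallback comes back to the route at 19.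

Step 12 (chelation-controlled reduction). The erythro:threo ratio may be modest, and the borohydride could begin to hydroborate the allyl group. The fallback replaces direct chelate control by a reduce-then-invert sequence. It sets out from 19, which is reduced under non-chelating Felkin–Anh control (L-Selectride, THF, −78 °C) to the threo alcohol (1S,2S)-2-(4-allyl-2,6-dimethoxyphenoxy)-1-(3,4-dimethoxyphenyl)propan-1-ol F3. Mitsunobu inversion at C1 with 4-nitrobenzoic acid (PPh3, DIAD, THF, 0 °C) gives (1R,2S)-2-(4-allyl-2,6-dimethoxyphenoxy)-1-(3,4-dimethoxyphenyl)propyl 4-nitrobenzoate F4. Methanolysis (K2CO3, MeOH, rt) releases the alcohol, and the fallback comes back to the route at 20.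

Step 4 (para-Claisen at 200 °C). Possible problems are tar formation, allyl-to-propenyl isomerisation and ortho migration with loss of methoxy. The fallback installs the allyl group by a polar cross-coupling instead of a sigmatropic shift. It sets out from 5, which is brominated para to the hydroxyl (NBS, CHCl3, −40 °C to rt) to give 4-bromo-2,6-dimethoxyphenol F5. Silylation (TBSCl, imidazole, DMF) gives (4-bromo-2,6-dimethoxyphenoxy)(tert-butyl)dimethylsilane F6. Magnesium insertion (Mg, THF) followed by allyl bromide with catalytic CuI gives (4-allyl-2,6-dimethoxyphenoxy)(tert-butyl)dimethylsilane F7. Desilylation with TBAF in THF at 0 °C brings the fallback back to the route at 9.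

**Further compounds**
F1 | step 11 | methyl (S)-2-(4-allyl-2,6-dimethoxyphenoxy)propanoate | C=CCc1cc(OC)c(O[C@@H](C)C(=O)OC)c(OC)c1
F2 | step 11 | (S)-2-(4-allyl-2,6-dimethoxyphenoxy)-N-methoxy-N-methylpropanamide | C=CCc1cc(OC)c(O[C@@H](C)C(=O)N(C)OC)c(OC)c1
F3 | step 12 | (1S,2S)-2-(4-allyl-2,6-dimethoxyphenoxy)-1-(3,4-dimethoxyphenyl)propan-1-ol | C=CCc1cc(OC)c(O[C@@H](C)[C@@H](O)c2ccc(OC)c(OC)c2)c(OC)c1
F4 | step 12 | (1R,2S)-2-(4-allyl-2,6-dimethoxyphenoxy)-1-(3,4-dimethoxyphenyl)propyl 4-nitrobenzoate | C=CCc1cc(OC)c(O[C@@H](C)[C@H](OC(=O)c2ccc(cc2)[N+](=O)[O-])c2ccc(OC)c(OC)c2)c(OC)c1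
F5 | step 4 | 4-bromo-2,6-dimethoxyphenol | COc1cc(Br)cc(OC)c1O
F6 | step 4 | (4-bromo-2,6-dimethoxyphenoxy)(tert-butyl)dimethylsilane | COc1cc(Br)cc(OC)c1O[Si](C)(C)C(C)(C)C
F7 | step 4 | (4-allyl-2,6-dimethoxyphenoxy)(tert-butyl)dimethylsilane | C=CCc1cc(OC)c(O[Si](C)(C)C(C)(C)C)c(OC)c1
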